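**Retrosynthetic overview**
- The aryl C5–CH2 bond is made last: bromide 13 and the cyclic sulfate of propane-1,3-diol (14) are joined by iodide ring-opening followed by Ni-catalysed reductive cross-electrophile coupling (two electrophilic carbons), with no protecting groups.
- Enabling feature: the sulfate oxygen sits three carbons from the aromatic carbon, so the O–CH2–CH2–CH2 array plus SO3 is the opened six-membered 1,3,2-dioxathiane 2,2-dioxide ring. C5 is the CH-flanked aromatic carbon para to ring oxygen O1 of the benzofuran, so its bromine can be carried from 4-bromoguaiacol.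
- The dihydrofuran ring (O1–C2–C3–C3a–C7a, the only ring formed) is closed at C2–C3 by an enantioselective Rh(II)-carbene 1,5-C–H insertion of aryldiazoacetate 9 (cis); C3 is then epimerised to trans and the ester reduced.
- 9 comes from 4-bromo-2-iodo-6-methoxyphenol (6), the vanillin-derived benzyl bromide 4 (O-alkylation) and ethyl diazoacetate (Pd-catalysed coupling at C–I).

Key step: step 10

Assumption 1: the hydrogen sulfate drawn is obtained by acidifying the sodium alkyl sulfate formed in step 10; the salt would be the storage form.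
Assumption 2: the (R)-configured phthaloyl-tert-leucinate dirhodium catalyst is taken to deliver the 2S series in step 7; both antipodes are commercial, and the other would be used if the first run shows the opposite sense.

Step 1
Reactants: 1 vanillin (4-hydroxy-3-methoxybenzaldehyde)
Product: 2 4-formyl-2-methoxyphenyl pivalate
Conditions: PivCl, Et3N, DMAP (cat.), CH2Cl2, 0 °C to rt
Reagents that add atoms: pivaloyl chloride, CC(C)(C)C(=O)Cl
Why: DMAP-catalysed acylation of the phenol gives a hindered aryl ester that should survive the carbonate alkylation and the Pd and Rh steps and be removable later by alkoxide.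

Step 2
Reactants: 2 4-formyl-2-methoxyphenyl pivalate
Product: 3 4-(hydroxymethyl)-2-methoxyphenyl pivalate
Conditions: NaBH4, THF/MeOH, 0 °C
Reagents that add atoms: none
Why: Borohydride reduction of the aldehyde is chemoselective over the hindered aryl pivalate at 0 °C.

Step 3
Reactants: 3 4-(hydroxymethyl)-2-methoxyphenyl pivalate
Product: 4 4-(bromomethyl)-2-methoxyphenyl pivalate
Conditions: PBr3, CH2Cl2, 0 °C
Reagents that add atoms: phosphorus tribromide, BrP(Br)Br
Why: Bromination of the benzylic alcohol via its phosphite ester (SN2) should be clean because the para-acyloxy group suppresses quinone methide formation.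

Step 4
Reactants: 5 4-bromo-2-methoxyphenol
Product: 6 4-bromo-2-iodo-6-methoxyphenol
Conditions: I2, NaHCO3, THF/H2O, 0 °C to rt
Reagents that add atoms: iodine, II
Why: Electrophilic aromatic iodination of the phenoxide should go to the only free position ortho to the hydroxyl group, the para position being blocked by bromine.

Step 5
Reactants: 6 4-bromo-2-iodo-6-methoxyphenol; 4 4-(bromomethyl)-2-methoxyphenyl pivalate
Product: 7 4-[(4-bromo-2-iodo-6-methoxyphenoxy)methyl]-2-methoxyphenyl pivalate
Conditions: K2CO3, DMF, rt
Reagents that add atoms: none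
Why: Williamson ether synthesis between the phenoxide and the reactive benzylic bromide should outpace any attack on the hindered pivalate.

Step 6
Reactants: 7 4-[(4-bromo-2-iodo-6-methoxyphenoxy)methyl]-2-methoxyphenyl pivalate; 8 ethyl diazoacetate
Product: 9 ethyl 2-{5-bromo-3-methoxy-2-[(3-methoxy-4-pivaloyloxyphenyl)methoxy]phenyl}-2-diazoacetate
Conditions: Pd(PPh3)4 (5 mol %), Ag2CO3 (0.5 equiv), Et3N, toluene, rt
Reagents that add atoms: none
Why: Pd-catalysed cross-coupling of an aryl iodide with an acceptor diazo compound (deprotonative C–H arylation that keeps the diazo group) should be selective for C–I over C–Br at room temperature.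

Step 7
Reactants: 9 ethyl 2-{5-bromo-3-methoxy-2-[(3-methoxy-4-pivaloyloxyphenyl)methoxy]phenyl}-2-diazoacetate
Product: 10 ethyl (2S,3R)-5-bromo-7-methoxy-2-(3-methoxy-4-pivaloyloxyphenyl)-2,3-dihydro-1-benzofuran-3-carboxylate (cis)
Conditions: Rh2(R-PTTL)4 (1 mol %), toluene, −78 to −60 °C
Reagents that add atoms: none
Why: Enantioselective intramolecular Rh(II)-carbene 1,5-C–H insertion into the ether-activated benzylic C–H closes the five-membered ring; the chiral carboxylate ligand sphere selects one enantiotopic hydrogen and so sets C2 as S, and the concerted three-centre transition state should give the cis ester (C3 R) kinetically.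

Step 8
Reactants: 10 ethyl (2S,3R)-5-bromo-7-methoxy-2-(3-methoxy-4-pivaloyloxyphenyl)-2,3-dihydro-1-benzofuran-3-carboxylate
Product: 12 ethyl (2S,3S)-5-bromo-2-(4-hydroxy-3-methoxyphenyl)-7-methoxy-2,3-dihydro-1-benzofuran-3-carboxylate (trans), via cis phenol ester 11 (not isolated)
Conditions: NaOEt (3 equiv), EtOH, 0 °C to rt; AcOH quench
Reagents that add atoms: none
Why: Ethoxide transesterification is expected to cleave the aryl pivalate first, and thermodynamic enolate epimerisation at C3 then places the ester trans to the C2 aryl group (C3 S), while C2 is kept because it has no acidic hydrogen and β-elimination of the ring oxygen is stereoelectronically disfavoured (C2–O lies orthogonal to the enolate π system).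

Step 9
Reactants: 12 ethyl (2S,3S)-5-bromo-2-(4-hydroxy-3-methoxyphenyl)-7-methoxy-2,3-dihydro-1-benzofuran-3-carboxylate
Product: 13 4-[(2S,3R)-5-bromo-3-(hydroxymethyl)-7-methoxy-2,3-dihydro-1-benzofuran-2-yl]-2-methoxyphenol (trans)
Conditions: LiBH4, THF (MeOH 1 equiv), 0 °C to rt
Reagents that add atoms: none
Why: Borohydride reduction of the ester to the primary alcohol leaves the aryl bromide and both stereocentres untouched (the C3 descriptor changes to R only through CIP priorities), and 13 would be recrystallised if its enantiomeric purity needs raising.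

Step 10
Reactants: 13 4-[(2S,3R)-5-bromo-3-(hydroxymethyl)-7-methoxy-2,3-dihydro-1-benzofuran-2-yl]-2-methoxyphenol; 14 1,3,2-dioxathiane 2,2-dioxide (propane-1,3-diol cyclic sulfate)
Product: 16 3-[(2S,3R)-2-(4-hydroxy-3-methoxyphenyl)-3-(hydroxymethyl)-7-methoxy-2,3-dihydro-1-benzofuran-5-yl]propyl hydrogen sulfate, via sodium 3-iodopropyl sulfate 15 (not isolated)
Conditions: 14 (2 equiv), NaI (2.2 equiv), DMA, rt, 1 h; then 13, NiBr2·glyme (10 mol %), dtbbpy (10 mol %), Zn (3 equiv), 60 °C; 1 M HCl, 0 °C; C18 reversed phase
Reagents that add atoms: none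
Why: Proposed new method: iodide opens the six-membered cyclic sulfate 14 by SN2 at carbon to give alkyl iodide 15, whose anionic sulfate monoester is no leaving group; (dtbbpy)Ni(0) then adds to the C5–Br bond of 13, a Ni(I) halide abstracts iodine from 15 to give the 3-(sulfonatooxy)propyl radical, aryl-Ni(II) captures it, and reductive elimination from Ni(III) forms the aryl–CH2 bond while Zn turns the catalyst over. The closest known reaction type is the Ni-catalysed reductive cross-electrophile coupling of aryl bromides with primary alkyl iodides, including alkyl sulfonates converted to iodides in the flask; new here is the cyclic sulfate as a latent 3-sulfatopropyl electrophile, so that the C–C bond and the finished sulfate monoester arrive in one operation. No ring is closed (the temporary dioxathiane ring is opened) and no stereocentre is formed or touched, C2 and C3 being remote from the metal. The step needs cross- over homo-coupling, which the different activation modes of the two electrophiles should secure (two-electron oxidative addition for C(sp2)–Br, halogen-atom abstraction for C(sp3)–I), and C–I over C–O selectivity, which the negative charge on the sulfate monoester secures. The free phenol and primary alcohol of 13 should not be alkylated because no base is present and all of 14 is consumed by iodide before 13 is added; the anionic product is separable from neutral by-products by its charge.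

**Compound list**
1 | vanillin (4-hydroxy-3-methoxybenzaldehyde) | COc1cc(C=O)ccc1O | starting material
2 | 4-formyl-2-methoxyphenyl pivalate | COc1cc(C=O)ccc1OC(=O)C(C)(C)C | intermediate
3 | 4-(hydroxymethyl)-2-methoxyphenyl pivalate | COc1cc(CO)ccc1OC(=O)C(C)(C)C | intermediate
4 | 4-(bromomethyl)-2-methoxyphenyl pivalate | COc1cc(CBr)ccc1OC(=O)C(C)(C)C | intermediate
5 | 4-bromo-2-methoxyphenol | COc1cc(Br)ccc1O | starting material
6 | 4-bromo-2-iodo-6-methoxyphenol | COc1cc(Br)cc(I)c1O | intermediate
7 | 4-[(4-bromo-2-iodo-6-methoxyphenoxy)methyl]-2-methoxyphenyl pivalate | COc1cc(Br)cc(I)c1OCc1ccc(OC(=O)C(C)(C)C)c(OC)c1 | intermediate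
8 | ethyl diazoacetate | CCOC(=O)C=[N+]=[N-] | starting material
9 | ethyl 2-{5-bromo-3-methoxy-2-[(3-methoxy-4-pivaloyloxyphenyl)methoxy]phenyl}-2-diazoacetate | CCOC(=O)C(=[N+]=[N-])c1cc(Br)cc(OC)c1OCc1ccc(OC(=O)C(C)(C)C)c(OC)c1 | intermediate
10 | ethyl (2S,3R)-5-bromo-7-methoxy-2-(3-methoxy-4-pivaloyloxyphenyl)-2,3-dihydro-1-benzofuran-3-carboxylate (cis) | COc1cc([C@H]2Oc3c(OC)cc(Br)cc3[C@H]2C(=O)OCC)ccc1OC(=O)C(C)(C)C | intermediate
11 | ethyl (2S,3R)-5-bromo-2-(4-hydroxy-3-methoxyphenyl)-7-methoxy-2,3-dihydro-1-benzofuran-3-carboxylate (cis phenol ester) | COc1cc([C@H]2Oc3c(OC)cc(Br)cc3[C@H]2C(=O)OCC)ccc1O | intermediate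
12 | ethyl (2S,3S)-5-bromo-2-(4-hydroxy-3-methoxyphenyl)-7-methoxy-2,3-dihydro-1-benzofuran-3-carboxylate (trans) | COc1cc([C@H]2Oc3c(OC)cc(Br)cc3[C@@H]2C(=O)OCC)ccc1O | intermediate
13 | 4-[(2S,3R)-5-bromo-3-(hydroxymethyl)-7-methoxy-2,3-dihydro-1-benzofuran-2-yl]-2-methoxyphenol (trans) | COc1cc([C@H]2Oc3c(OC)cc(Br)cc3[C@@H]2CO)ccc1O | intermediate
14 | 1,3,2-dioxathiane 2,2-dioxide (propane-1,3-diol cyclic sulfate) | O=S1(=O)OCCCO1 | starting material
15 | sodium 3-iodopropyl sulfate | [Na+].[O-]S(=O)(=O)OCCCI | intermediate
16 | 3-[(2S,3R)-2-(4-hydroxy-3-methoxyphenyl)-3-(hydroxymethyl)-7-methoxy-2,3-dihydro-1-benzofuran-5-yl]propyl hydrogen sulfate | COc1cc([C@H]2Oc3c(OC)cc(CCCOS(=O)(=O)O)cc3[C@@H]2CO)ccc1O | target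

Total step count: 10. Longest linear sequence: 9 steps (steps 1–3, then 5–10, from vanillin).

**Steps most likely to fail**

Step 10 (proposed new method). Hydrodebromination or homocoupling of the electron-rich aryl bromide may outrun radical capture, or iodide 15 may be reduced at zinc and then protonated by the free hydroxyl groups, so the chain is consumed without C–C bond formation. The fallback uses known reaction types and reverses the polarity of the aryl partner. It sets out from 13, whose two hydroxyl groups would be silylated (TBSCl, imidazole, DMF) to give tert-butyl{[(2S,3R)-5-bromo-2-(4-tert-butyldimethylsilyloxy-3-methoxyphenyl)-7-methoxy-2,3-dihydro-1-benzofuran-3-yl]methoxy}dimethylsilane F1. Bromine–lithium exchange (t-BuLi, THF, −78 °C), transmetalation (MgBr2·OEt2, then CuI cat.) and the known copper-catalysed SN2 opening of cyclic sulfate 14 by the aryl Grignard reagent would give the bis-silylated 3-arylpropyl hydrogen sulfate F2 as its salt. Desilylation with TBAF in THF and brief acidification would return to the route at 16.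

Step 7. Enantioface discrimination may be insufficient or of the wrong sense with this ortho-methoxy, para-acyloxy substrate, or carbene dimerisation may compete at low temperature. The fallback replaces catalyst control by racemic synthesis and resolution. It sets out from 9, which with achiral Rh2(OAc)4 in CH2Cl2 should give the racemic cis ester, that is 10 together with its enantiomer ethyl (2R,3S)-5-bromo-7-methoxy-2-(3-methoxy-4-pivaloyloxyphenyl)-2,3-dihydro-1-benzofuran-3-carboxylate F3. NaOEt in EtOH would convert the pair into 12 and its enantiomer ethyl (2R,3R)-5-bromo-2-(4-hydroxy-3-methoxyphenyl)-7-methoxy-2,3-dihydro-1-benzofuran-3-carboxylate F4. Preparative chromatography on a chiral polysaccharide phase would then deliver 12, where the fallback rejoins the route.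

Step 6. The diazo partner may decompose (carbene dimerisation, azine formation) faster than oxidative addition into the hindered C–I bond, or the C–Br bond may start to react. The fallback builds the diazo ester in two known steps. It sets out from 7, which would be coupled with the Reformatsky reagent of ethyl bromoacetate (BrZnCH2CO2Et, Pd(PPh3)4, THF/DMPU, rt) to give ethyl 2-{5-bromo-3-methoxy-2-[(3-methoxy-4-pivaloyloxyphenyl)methoxy]phenyl}acetate F5. Regitz diazo transfer (p-ABSA, DBU, MeCN, 0 °C to rt) would return to the route at 9.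

**Further compounds**
F1 | step 10 | tert-butyl{[(2S,3R)-5-bromo-2-(4-tert-butyldimethylsilyloxy-3-methoxyphenyl)-7-methoxy-2,3-dihydro-1-benzofuran-3-yl]methoxy}dimethylsilane | COc1cc([C@H]2Oc3c(OC)cc(Br)cc3[C@@H]2CO[Si](C)(C)C(C)(C)C)ccc1O[Si](C)(C)C(C)(C)C
F2 | step 10 | 3-[(2S,3R)-2-(4-tert-butyldimethylsilyloxy-3-methoxyphenyl)-3-(tert-butyldimethylsilyloxymethyl)-7-methoxy-2,3-dihydro-1-benzofuran-5-yl]propyl hydrogen sulfate | COc1cc([C@H]2Oc3c(OC)cc(CCCOS(=O)(=O)O)cc3[C@@H]2CO[Si](C)(C)C(C)(C)C)ccc1O[Si](C)(C)C(C)(C)C
F3 | step 7 | ethyl (2R,3S)-5-bromo-7-methoxy-2-(3-methoxy-4-pivaloyloxyphenyl)-2,3-dihydro-1-benzofuran-3-carboxylate | COc1cc([C@@H]2Oc3c(OC)cc(Br)cc3[C@@H]2C(=O)OCC)ccc1OC(=O)C(C)(C)C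
F4 | step 7 | ethyl (2R,3R)-5-bromo-2-(4-hydroxy-3-methoxyphenyl)-7-methoxy-2,3-dihydro-1-benzofuran-3-carboxylate | COc1cc([C@@H]2Oc3c(OC)cc(Br)cc3[C@H]2C(=O)OCC)ccc1O
F5 | step 6 | ethyl 2-{5-bromo-3-methoxy-2-[(3-methoxy-4-pivaloyloxyphenyl)methoxy]phenyl}acetate | CCOC(=O)Cc1cc(Br)cc(OC)c1OCc1ccc(OC(=O)C(C)(C)C)c(OC)c1
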